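The plan disconnects the C8–C9 bond between the two ring methylenes of the seven-membered lactone (C7–C8–C9–C10=C11–C(=O)–O). C8 sits on the fully substituted carbinol carbon C7, so it can be carried as a non-enolisable α-acyloxy aldehyde, while C9 is the vinylogous γ-carbon of the lactone's own α-homoprenyl enoate. The key step is an intramolecular vinylogous Horner–Wadsworth–Emmons closure of a C7 ester carrying a C9 phosphonate onto the C8 aldehyde; it gives an oxepin-2(7H)-one whose C8=C9 bond is the only disubstituted alkene and is then saturated with diimide. C6 and C7 stem from Sharpless epoxidation of 8-hydroxygeranyl acetate and invertive hydrolysis at C7.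

Key step: step 11

Remark: locants C1–C15 are those of the open-chain skeleton (C1 = CH2OAc, C6 = secondary carbinol, C7 = lactone carbinol carbon, C8 and C9 = ring methylenes, C10=C11 = ring alkene, C12–C15 = homoprenyl chain).

Step 1
Reactants: 1 geranyl acetate [(2E)-3,7-dimethylocta-2,6-dien-1-yl acetate]
Product: 2 (2E,6E)-8-hydroxy-3,7-dimethylocta-2,6-dien-1-yl acetate
Conditions: SeO2 (cat.), tBuOOH, salicylic acid (cat.), CH2Cl2, 20 °C
Reagents that add atoms: tert-butyl hydroperoxide, CC(C)(C)OO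
Why: SeO2-catalysed allylic oxidation (ene reaction, then [2,3]-sigmatropic shift) should hydroxylate the (E)-methyl group of the electron-rich terminal alkene, the C2=C3 alkene being deactivated by the allylic acetate.

Step 2
Reactants: 2 (2E,6E)-8-hydroxy-3,7-dimethylocta-2,6-dien-1-yl acetate
Product: 3 (2E)-5-[(2R,3R)-3-(hydroxymethyl)-3-methyloxiran-2-yl]-3-methylpent-2-en-1-yl acetate (the 6R,7R epoxide)
Conditions: Ti(OiPr)4 (cat.), D-(−)-diethyl tartrate (cat.), tBuOOH, 4 Å molecular sieves, CH2Cl2, −20 °C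
Reagents that add atoms: tert-butyl hydroperoxide, CC(C)(C)OO
Why: Sharpless asymmetric epoxidation with D-(−)-diethyl tartrate should deliver oxygen to the face that gives the (6R,7R)-epoxide, and only the alkene with a free allylic hydroxyl should react.

Step 3
Reactants: 3 (2E)-5-[(2R,3R)-3-(hydroxymethyl)-3-methyloxiran-2-yl]-3-methylpent-2-en-1-yl acetate
Product: 4 (2E,6R,7S)-6,7,8-trihydroxy-3,7-dimethyloct-2-en-1-yl acetate
Conditions: HClO4 (cat.), THF/H2O, 0 °C
Reagents that add atoms: water, O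
Why: Acid-catalysed epoxide hydrolysis should occur by backside attack of water at the tertiary carbon C7 of the protonated epoxide (inversion at C7, retention at C6), which sets the (6R,7S) relationship of the target.

Step 4
Reactants: 4 (2E,6R,7S)-6,7,8-trihydroxy-3,7-dimethyloct-2-en-1-yl acetate
Product: 5 (2E,6R,7S)-7-hydroxy-3,7-dimethyl-6,8-bis(triethylsilyloxy)oct-2-en-1-yl acetate
Conditions: Et3SiCl (2.2 equiv), imidazole, DMF, 0 °C
Reagents that add atoms: chlorotriethylsilane, CC[Si](Cl)(CC)CC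
Why: Silyl ether formation should take place at the primary and the secondary hydroxyl only, the tertiary C7 hydroxyl being too hindered for the chlorosilane.

Step 5
Reactants: 6 2,2,6-trimethyl-4H-1,3-dioxin-4-one
Product: 7 diethyl [(2,2-dimethyl-4-oxo-4H-1,3-dioxin-6-yl)methyl]phosphonate
Conditions: LiN(iPr)2 (2 equiv), THF, −78 °C; then ClP(O)(OEt)2
Reagents that add atoms: diethyl chlorophosphate, CCOP(=O)(Cl)OCC
Why: Kinetic γ-deprotonation gives the dioxinone dienolate, which should undergo C-phosphorylation at the exocyclic carbon (nucleophilic substitution at phosphorus), the second equivalent of base absorbing the acidity of the product.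

Step 6
Reactants: 5 (2E,6R,7S)-7-hydroxy-3,7-dimethyl-6,8-bis(triethylsilyloxy)oct-2-en-1-yl acetate; 7 diethyl [(2,2-dimethyl-4-oxo-4H-1,3-dioxin-6-yl)methyl]phosphonate
Product: 9 (2E,6R,7S)-7-{[4-(diethoxyphosphoryl)-3-oxobutanoyl]oxy}-3,7-dimethyl-6,8-bis(triethylsilyloxy)oct-2-en-1-yl acetate, via acylketene 8 (not isolated)
Conditions: toluene, 110 °C
Reagents that add atoms: none
Why: Thermal retro-hetero-Diels–Alder cleavage of the dioxinone releases acetone and an acylketene, whose concerted addition to the hindered tertiary hydroxyl (acylketene acetoacetylation) should give the β-keto ester without touching C6 or C7.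

Step 7
Reactants: 9 (2E,6R,7S)-7-{[4-(diethoxyphosphoryl)-3-oxobutanoyl]oxy}-3,7-dimethyl-6,8-bis(triethylsilyloxy)oct-2-en-1-yl acetate; 10 5-bromo-2-methylpent-2-ene
Product: 11 (2E,6R,7S)-7-{[4-(diethoxyphosphoryl)-2-(4-methylpent-3-en-1-yl)-3-oxobutanoyl]oxy}-3,7-dimethyl-6,8-bis(triethylsilyloxy)oct-2-en-1-yl acetate (both epimers at C11)
Conditions: K2CO3, NaI (cat.), acetone, 56 °C
Reagents that add atoms: none
Why: C-Alkylation (SN2) of the β-keto ester enolate should occur at C11, which lies between ketone and ester and is more acidic than the phosphonate-bearing C9; the new centre is erased in step 9.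

Step 8
Reactants: 11 (2E,6R,7S)-7-{[4-(diethoxyphosphoryl)-2-(4-methylpent-3-en-1-yl)-3-oxobutanoyl]oxy}-3,7-dimethyl-6,8-bis(triethylsilyloxy)oct-2-en-1-yl acetate
Product: 12 (2E,6R,7S)-7-{[4-(diethoxyphosphoryl)-3-hydroxy-2-(4-methylpent-3-en-1-yl)butanoyl]oxy}-3,7-dimethyl-6,8-bis(triethylsilyloxy)oct-2-en-1-yl acetate (diastereomers at C10 and C11)
Conditions: NaBH4, MeOH, −20 °C
Reagents that add atoms: none
Why: Borohydride reduction should reduce the ketone chemoselectively in the presence of the esters; the carbinol configuration is irrelevant because it is removed in step 9.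

Step 9
Reactants: 12 (2E,6R,7S)-7-{[4-(diethoxyphosphoryl)-3-hydroxy-2-(4-methylpent-3-en-1-yl)butanoyl]oxy}-3,7-dimethyl-6,8-bis(triethylsilyloxy)oct-2-en-1-yl acetate
Product: 14 (2E,6R,7S)-7-{[(2E)-4-(diethoxyphosphoryl)-2-(4-methylpent-3-en-1-yl)but-2-enoyl]oxy}-3,7-dimethyl-6,8-bis(triethylsilyloxy)oct-2-en-1-yl acetate, via mesylate 13 (not isolated)
Conditions: MsCl, Et3N, CH2Cl2, 0 °C; then DBU, 20 °C
Reagents that add atoms: none
Why: Mesylation followed by E1cB elimination through the ester enolate should give the conjugated enoate; its geometry and any deconjugated isomer are immaterial because all converge on one delocalised anion in step 11.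

Step 10
Reactants: 14 (2E,6R,7S)-7-{[(2E)-4-(diethoxyphosphoryl)-2-(4-methylpent-3-en-1-yl)but-2-enoyl]oxy}-3,7-dimethyl-6,8-bis(triethylsilyloxy)oct-2-en-1-yl acetate
Product: 15 (2E,6R,7R)-7-{[(2E)-4-(diethoxyphosphoryl)-2-(4-methylpent-3-en-1-yl)but-2-enoyl]oxy}-3,7-dimethyl-8-oxo-6-(triethylsilyloxy)oct-2-en-1-yl acetate (C7 spatially unchanged; the descriptor changes because C8 now outranks C6)
Conditions: (COCl)2, DMSO, CH2Cl2, −78 to −30 °C; then Et3N
Reagents that add atoms: none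
Why: Swern oxidation should cleave and oxidise the primary triethylsilyl ether directly to the aldehyde while the secondary silyl ether survives; the aldehyde has no α-hydrogen, so C7 cannot epimerise.

Step 11
Reactants: 15 (2E,6R,7R)-7-{[(2E)-4-(diethoxyphosphoryl)-2-(4-methylpent-3-en-1-yl)but-2-enoyl]oxy}-3,7-dimethyl-8-oxo-6-(triethylsilyloxy)oct-2-en-1-yl acetate
Product: 16 (2E,6R)-3-methyl-6-[(2S)-2-methyl-6-(4-methylpent-3-en-1-yl)-7-oxo-2,7-dihydrooxepin-2-yl]-6-(triethylsilyloxy)hex-2-en-1-yl acetate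
Conditions: LiCl, DBU, MeCN, 0.002 M, 20 to 50 °C
Reagents that add atoms: none
Why: Reversible deprotonation of the allylic phosphonate gives a delocalised C9–C10–C11 anion that can equilibrate its C10=C11 geometry, and its phosphorus-bearing terminus C9 adds to the C8 aldehyde to give a β-oxido phosphonate that collapses through an oxaphosphetane with loss of diethyl phosphate. The closest known reaction type is the vinylogous Horner–Wadsworth–Emmons olefination of 4-phosphonocrotonates under LiCl/amidine-base conditions, which is used intramolecularly for unsaturated lactones. The seven-membered ring (C7, C8, C9, C10, C11, carbonyl carbon, O) closes by a 7-exo-trig addition to the aldehyde. No stereocentre is created: the new C8=C9 alkene can only be cis inside the ring, and C6 and C7 are untouched. The step needs attack through C9 rather than C11 and ring closure rather than oligomerisation: addition through C11 gives an aldolate that has no elimination pathway and reverts, only the C9 adduct is drained irreversibly, and high dilution suppresses intermolecular olefination.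

Step 12
Reactants: 16 (2E,6R)-3-methyl-6-[(2S)-2-methyl-6-(4-methylpent-3-en-1-yl)-7-oxo-2,7-dihydrooxepin-2-yl]-6-(triethylsilyloxy)hex-2-en-1-yl acetate
Product: 17 (2E,6R)-3-methyl-6-[(2S)-2-methyl-6-(4-methylpent-3-en-1-yl)-7-oxo-2,3,4,7-tetrahydrooxepin-2-yl]-6-(triethylsilyloxy)hex-2-en-1-yl acetate
Conditions: 2-nitrobenzenesulfonohydrazide, Et3N, CH2Cl2, 20 °C
Reagents that add atoms: none
Why: Diimide reduction (concerted syn transfer of H2) slows sharply with alkene substitution, so the only 1,2-disubstituted alkene, C8=C9 at the diene terminus, should be saturated while the three trisubstituted alkenes remain.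

Step 13
Reactants: 17 (2E,6R)-3-methyl-6-[(2S)-2-methyl-6-(4-methylpent-3-en-1-yl)-7-oxo-2,3,4,7-tetrahydrooxepin-2-yl]-6-(triethylsilyloxy)hex-2-en-1-yl acetate
Product: 18 (2E,6R)-6-hydroxy-3-methyl-6-[(2S)-2-methyl-6-(4-methylpent-3-en-1-yl)-7-oxo-2,3,4,7-tetrahydrooxepin-2-yl]hex-2-en-1-yl acetate (target)
Conditions: HF·pyridine, pyridine/THF, 0 °C
Reagents that add atoms: none
Why: Fluoride-mediated silyl ether cleavage should free the C6 hydroxyl under mildly acidic conditions that leave the tertiary lactone and the allylic acetate in place and do not promote acyl migration.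

Compound list
1 | geranyl acetate, (2E)-3,7-dimethylocta-2,6-dien-1-yl acetate | CC(=O)OC/C=C(\C)CCC=C(C)C | starting material
2 | (2E,6E)-8-hydroxy-3,7-dimethylocta-2,6-dien-1-yl acetate | CC(=O)OC/C=C(\C)CC/C=C(\C)CO | intermediate
3 | (2E)-5-[(2R,3R)-3-(hydroxymethyl)-3-methyloxiran-2-yl]-3-methylpent-2-en-1-yl acetate | CC(=O)OC/C=C(\C)CC[C@H]1O[C@]1(C)CO | intermediate
4 | (2E,6R,7S)-6,7,8-trihydroxy-3,7-dimethyloct-2-en-1-yl acetate | CC(=O)OC/C=C(\C)CC[C@@H](O)[C@](O)(C)CO | intermediate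
5 | (2E,6R,7S)-7-hydroxy-3,7-dimethyl-6,8-bis(triethylsilyloxy)oct-2-en-1-yl acetate | CC(=O)OC/C=C(\C)CC[C@@H](O[Si](CC)(CC)CC)[C@](O)(C)CO[Si](CC)(CC)CC | intermediate
6 | 2,2,6-trimethyl-4H-1,3-dioxin-4-one | CC1=CC(=O)OC(C)(C)O1 | starting material
7 | diethyl [(2,2-dimethyl-4-oxo-4H-1,3-dioxin-6-yl)methyl]phosphonate | CCOP(=O)(OCC)CC1=CC(=O)OC(C)(C)O1 | intermediate
8 | diethyl (2,4-dioxobut-3-en-1-yl)phosphonate (acylketene) | CCOP(=O)(OCC)CC(=O)C=C=O | intermediate
9 | (2E,6R,7S)-7-{[4-(diethoxyphosphoryl)-3-oxobutanoyl]oxy}-3,7-dimethyl-6,8-bis(triethylsilyloxy)oct-2-en-1-yl acetate | CC(=O)OC/C=C(\C)CC[C@@H](O[Si](CC)(CC)CC)[C@](OC(=O)CC(=O)CP(=O)(OCC)OCC)(C)CO[Si](CC)(CC)CC | intermediate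
10 | 5-bromo-2-methylpent-2-ene | CC(C)=CCCBr | starting material
11 | (2E,6R,7S)-7-{[4-(diethoxyphosphoryl)-2-(4-methylpent-3-en-1-yl)-3-oxobutanoyl]oxy}-3,7-dimethyl-6,8-bis(triethylsilyloxy)oct-2-en-1-yl acetate | CC(=O)OC/C=C(\C)CC[C@@H](O[Si](CC)(CC)CC)[C@](OC(=O)C(CCC=C(C)C)C(=O)CP(=O)(OCC)OCC)(C)CO[Si](CC)(CC)CC | intermediate
12 | (2E,6R,7S)-7-{[4-(diethoxyphosphoryl)-3-hydroxy-2-(4-methylpent-3-en-1-yl)butanoyl]oxy}-3,7-dimethyl-6,8-bis(triethylsilyloxy)oct-2-en-1-yl acetate | CC(=O)OC/C=C(\C)CC[C@@H](O[Si](CC)(CC)CC)[C@](OC(=O)C(CCC=C(C)C)C(O)CP(=O)(OCC)OCC)(C)CO[Si](CC)(CC)CC | intermediate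
13 | (2E,6R,7S)-7-{[4-(diethoxyphosphoryl)-3-(methanesulfonyloxy)-2-(4-methylpent-3-en-1-yl)butanoyl]oxy}-3,7-dimethyl-6,8-bis(triethylsilyloxy)oct-2-en-1-yl acetate | CC(=O)OC/C=C(\C)CC[C@@H](O[Si](CC)(CC)CC)[C@](OC(=O)C(CCC=C(C)C)C(OS(C)(=O)=O)CP(=O)(OCC)OCC)(C)CO[Si](CC)(CC)CC | intermediate
14 | (2E,6R,7S)-7-{[(2E)-4-(diethoxyphosphoryl)-2-(4-methylpent-3-en-1-yl)but-2-enoyl]oxy}-3,7-dimethyl-6,8-bis(triethylsilyloxy)oct-2-en-1-yl acetate | CC(=O)OC/C=C(\C)CC[C@@H](O[Si](CC)(CC)CC)[C@](OC(=O)/C(CCC=C(C)C)=C/CP(=O)(OCC)OCC)(C)CO[Si](CC)(CC)CC | intermediate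
15 | (2E,6R,7R)-7-{[(2E)-4-(diethoxyphosphoryl)-2-(4-methylpent-3-en-1-yl)but-2-enoyl]oxy}-3,7-dimethyl-8-oxo-6-(triethylsilyloxy)oct-2-en-1-yl acetate | CC(=O)OC/C=C(\C)CC[C@@H](O[Si](CC)(CC)CC)[C@](OC(=O)/C(CCC=C(C)C)=C/CP(=O)(OCC)OCC)(C)C=O | intermediate
16 | (2E,6R)-3-methyl-6-[(2S)-2-methyl-6-(4-methylpent-3-en-1-yl)-7-oxo-2,7-dihydrooxepin-2-yl]-6-(triethylsilyloxy)hex-2-en-1-yl acetate | CC(=O)OC/C=C(\C)CC[C@@H](O[Si](CC)(CC)CC)[C@]1(C)C=CC=C(CCC=C(C)C)C(=O)O1 | intermediate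
17 | (2E,6R)-3-methyl-6-[(2S)-2-methyl-6-(4-methylpent-3-en-1-yl)-7-oxo-2,3,4,7-tetrahydrooxepin-2-yl]-6-(triethylsilyloxy)hex-2-en-1-yl acetate | CC(=O)OC/C=C(\C)CC[C@@H](O[Si](CC)(CC)CC)[C@]1(C)CCC=C(CCC=C(C)C)C(=O)O1 | intermediate
18 | (2E,6R)-6-hydroxy-3-methyl-6-[(2S)-2-methyl-6-(4-methylpent-3-en-1-yl)-7-oxo-2,3,4,7-tetrahydrooxepin-2-yl]hex-2-en-1-yl acetate | CC(=O)OC/C=C(\C)CC[C@@H](O)[C@]1(C)CCC=C(CCC=C(C)C)C(=O)O1 | target

Total steps: 13. Longest linear sequence: 12 (steps 1–4 and 6–13).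

Steps most likely to fail

Step 11 (key step). The strained seven-membered closure may be outpaced by intermolecular olefination, or the ambident anion may be held at C11 long enough for base-induced decomposition. The fallback sets out from 11 and returns at 17, closing the ring one oxidation level higher with a non-ambident β-keto phosphonate. Oxidation of the primary silyl ether of 11 as in step 10 should give (2E,6R,7R)-7-{[4-(diethoxyphosphoryl)-2-(4-methylpent-3-en-1-yl)-3-oxobutanoyl]oxy}-3,7-dimethyl-8-oxo-6-(triethylsilyloxy)oct-2-en-1-yl acetate F2. Intramolecular Horner–Wadsworth–Emmons reaction (K2CO3, 18-crown-6, toluene, high dilution) should then give the cyclic enone (2E,6R)-3-methyl-6-[(2S)-2-methyl-6-(4-methylpent-3-en-1-yl)-5,7-dioxo-2,5,6,7-tetrahydrooxepin-2-yl]-6-(triethylsilyloxy)hex-2-en-1-yl acetate F3. Conjugate reduction with [(Ph3P)CuH]6 should give the saturated β-keto lactone (2E,6R)-3-methyl-6-[(2S)-2-methyl-6-(4-methylpent-3-en-1-yl)-5,7-dioxooxepan-2-yl]-6-(triethylsilyloxy)hex-2-en-1-yl acetate F4, and NaBH4 the β-hydroxy lactone (2E,6R)-6-[(2S)-5-hydroxy-2-methyl-6-(4-methylpent-3-en-1-yl)-7-oxooxepan-2-yl]-3-methyl-6-(triethylsilyloxy)hex-2-en-1-yl acetate F5. Mesylation to (2E,6R)-6-[(2S)-5-(methanesulfonyloxy)-2-methyl-6-(4-methylpent-3-en-1-yl)-7-oxooxepan-2-yl]-3-methyl-6-(triethylsilyloxy)hex-2-en-1-yl acetate F6 and DBU elimination should give 17.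

Step 12. Diimide may discriminate poorly between C8=C9 and the trisubstituted alkenes, or over-reduce. The fallback sets out from 16 and returns at 17. 1,4-Hydrogenation with (naphthalene)Cr(CO)3 and H2 in THF engages only the s-cis conjugated diene and should give the β,γ-unsaturated lactone (2E,6R)-3-methyl-6-[(2S)-2-methyl-6-(4-methylpent-3-en-1-yl)-7-oxo-2,3,6,7-tetrahydrooxepin-2-yl]-6-(triethylsilyloxy)hex-2-en-1-yl acetate F7. Isomerisation into conjugation with DBU should then give 17.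

Step 3. Opening with carbocation character may erode the inversion at C7, and the C2=C3 alkene may take part in a cation–olefin cyclisation. The fallback sets out from 3 and returns at 4. Payne rearrangement and opening with aqueous NaOH in tBuOH proceeds by two SN2 events (the C8 alkoxide attacks C7 with inversion, then hydroxide attacks C8); it also cleaves the acetate and should give (2E,6R,7S)-3,7-dimethyloct-2-ene-1,6,7,8-tetrol F1. Selective acetylation of the unhindered allylic primary hydroxyl (acetyl chloride, 2,4,6-collidine, CH2Cl2, −78 °C) should return 4.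

Further compounds
F1 | step 3 | (2E,6R,7S)-3,7-dimethyloct-2-ene-1,6,7,8-tetrol | OC/C=C(\C)CC[C@@H](O)[C@](O)(C)CO
F2 | step 11 | (2E,6R,7R)-7-{[4-(diethoxyphosphoryl)-2-(4-methylpent-3-en-1-yl)-3-oxobutanoyl]oxy}-3,7-dimethyl-8-oxo-6-(triethylsilyloxy)oct-2-en-1-yl acetate | CC(=O)OC/C=C(\C)CC[C@@H](O[Si](CC)(CC)CC)[C@](OC(=O)C(CCC=C(C)C)C(=O)CP(=O)(OCC)OCC)(C)C=O
F3 | step 11 | (2E,6R)-3-methyl-6-[(2S)-2-methyl-6-(4-methylpent-3-en-1-yl)-5,7-dioxo-2,5,6,7-tetrahydrooxepin-2-yl]-6-(triethylsilyloxy)hex-2-en-1-yl acetate | CC(=O)OC/C=C(\C)CC[C@@H](O[Si](CC)(CC)CC)[C@]1(C)C=CC(=O)C(CCC=C(C)C)C(=O)O1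
F4 | step 11 | (2E,6R)-3-methyl-6-[(2S)-2-methyl-6-(4-methylpent-3-en-1-yl)-5,7-dioxooxepan-2-yl]-6-(triethylsilyloxy)hex-2-en-1-yl acetate | CC(=O)OC/C=C(\C)CC[C@@H](O[Si](CC)(CC)CC)[C@]1(C)CCC(=O)C(CCC=C(C)C)C(=O)O1
F5 | step 11 | (2E,6R)-6-[(2S)-5-hydroxy-2-methyl-6-(4-methylpent-3-en-1-yl)-7-oxooxepan-2-yl]-3-methyl-6-(triethylsilyloxy)hex-2-en-1-yl acetate | CC(=O)OC/C=C(\C)CC[C@@H](O[Si](CC)(CC)CC)[C@]1(C)CCC(O)C(CCC=C(C)C)C(=O)O1
F6 | step 11 | (2E,6R)-6-[(2S)-5-(methanesulfonyloxy)-2-methyl-6-(4-methylpent-3-en-1-yl)-7-oxooxepan-2-yl]-3-methyl-6-(triethylsilyloxy)hex-2-en-1-yl acetate | CC(=O)OC/C=C(\C)CC[C@@H](O[Si](CC)(CC)CC)[C@]1(C)CCC(OS(C)(=O)=O)C(CCC=C(C)C)C(=O)O1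
F7 | step 12 | (2E,6R)-3-methyl-6-[(2S)-2-methyl-6-(4-methylpent-3-en-1-yl)-7-oxo-2,3,6,7-tetrahydrooxepin-2-yl]-6-(triethylsilyloxy)hex-2-en-1-yl acetate | CC(=O)OC/C=C(\C)CC[C@@H](O[Si](CC)(CC)CC)[C@]1(C)CC=CC(CCC=C(C)C)C(=O)O1
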